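**Plan**

- Retrosynthesis: both acetates are removed; the side chain is cut at the bond between its CH(CH2O) carbon and the lactone β-carbon and at the lactone Cα–O bond (azaenolate + furan-2(5H)-one + electrophilic oxygen). The seven-membered ring is then cut at the two bonds that join its central CH2–CH2 unit to the methylene-bearing ring carbon and to the CH2 next to the CMe2 carbon (ethylene leaves), after those two carbons are re-joined to each other.
- Enabling feature: the ring carbon that carries the exocyclic =CH2 and the ring CH2 bonded to the CMe2 carbon are separated only by CH2–CH2. Joined directly, they are the C=C of a cyclopentene-1-carboxylate inside a cis-bicyclo[3.3.0]octene, with the =CH2 carbon as the ester carbon. Enoate–ethylene [2+2] builds a cyclobutane on that C=C; the ester-derived CH2 radical then opens the shared bond, which gives the cycloheptane and the 1,1-disubstituted alkene at once.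
- Forward order: cyclopentane (ozonolysis/aldol of (R)-p-menth-1-ene) → second five-membered ring by Rh-carbenoid C–H insertion (creates CMe2) → quaternary carbon by Mukaiyama–Michael addition → enoate → cyclobutane with ethylene → seven-membered ring by radical fragmentation → side chain and lactone → acetates.
- Stereochemistry: the CMe2-bearing ring-fusion carbon comes from (R)-p-menth-1-ene. The quaternary carbon and the second ring-fusion carbon come from convex-face addition and cis-bicyclo[3.3.0] protonation. The cyclobutane centres are erased again, so the photoaddition needs no facial control. The three side-chain centres come from the SAMP auxiliary, a staggered Michael transition state and trans hydroxylation of the lactone enolate.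

Key step: step 9

Remark: step 9 can give two cyclobutane isomers (ethylene on the convex or the concave face of the bicycle); 17–19 are drawn as the convex-face isomer and the other is carried along, because both should give 20 in step 12.

**Route**

Step 1
Reactants: 1 (R)-(+)-p-menth-1-ene
Product: 3 (3R)-6-oxo-3-(propan-2-yl)heptanal, via ozonide 2 (not isolated)
Conditions: O3, CH2Cl2, −78 °C; then Me2S, −78 °C → rt
Reagents that add atoms: ozone, [O-][O+]=O
Why: Ozonolysis with reductive work-up cleaves the only (trisubstituted) alkene to the keto aldehyde and leaves the stereocentre, which is not α to a carbonyl, untouched.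

Step 2
Reactants: 3 (3R)-6-oxo-3-(propan-2-yl)heptanal
Product: 4 (5S)-2-methyl-5-(propan-2-yl)cyclopent-1-ene-1-carbaldehyde
Conditions: piperidine (cat.), AcOH (cat.), benzene, 80 °C, Dean–Stark
Reagents that add atoms: none
Why: Intramolecular aldol condensation through the aldehyde enamine, whose α-carbon attacks the methyl ketone to close the five-membered ring, should give the conjugated enal as known for the limonene-derived analogue.

Step 3
Reactants: 4 (5S)-2-methyl-5-(propan-2-yl)cyclopent-1-ene-1-carbaldehyde
Product: 5 (5S)-2-methyl-5-(propan-2-yl)cyclopent-1-ene-1-carboxylic acid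
Conditions: NaClO2, NaH2PO4, 2-methyl-2-butene, t-BuOH/H2O, rt
Reagents that add atoms: sodium chlorite, [Na+].[O-]Cl=O
Why: Pinnick oxidation is selective for the aldehyde, and the scavenger protects the tetrasubstituted alkene from hypochlorite.

Step 4
Reactants: 5 (5S)-2-methyl-5-(propan-2-yl)cyclopent-1-ene-1-carboxylic acid
Product: 7 2-diazo-1-[(5S)-2-methyl-5-(propan-2-yl)cyclopent-1-en-1-yl]ethan-1-one, via acid chloride 6 (not isolated)
Conditions: (COCl)2, DMF (cat.), CH2Cl2, 0 °C → rt, concentrate; then TMSCHN2, THF/MeCN, 0 °C
Reagents that add atoms: oxalyl chloride, O=C(Cl)C(=O)Cl (Cl of intermediate 6 only); (trimethylsilyl)diazomethane, C[Si](C)(C)C=[N+]=[N-]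
Why: Acylation of (trimethylsilyl)diazomethane by the acid chloride (Arndt–Eistert-type diazoketone synthesis) should give the diazomethyl ketone without touching the stereocentre.

Step 5
Reactants: 7 2-diazo-1-[(5S)-2-methyl-5-(propan-2-yl)cyclopent-1-en-1-yl]ethan-1-one
Product: 8 (3aS)-3,3,6-trimethyl-3,3a,4,5-tetrahydropentalen-1(2H)-one
Conditions: Rh2(OAc)4 (1 mol %), CH2Cl2, rt, slow addition of 7
Reagents that add atoms: none
Why: Rh(II)-carbenoid 1,5-insertion (Taber type) into the electron-rich tertiary C–H of the isopropyl group should close the second five-membered ring and create the CMe2 carbon, the existing stereocentre being only a spectator.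

Step 6
Reactants: 8 (3aS)-3,3,6-trimethyl-3,3a,4,5-tetrahydropentalen-1(2H)-one; 9 N,N-dimethylacetamide
Product: 12 2-(1,4,4-trimethyl-6-oxooctahydropentalen-1-yl)-N,N-dimethylacetamide (cis-fused; amide arm syn to H-3a and H-6a), via silyl ketene aminal 10 (not isolated), via silyl enol ether 11 (not isolated)
Conditions: 9, TMSOTf (1.3 equiv), i-Pr2NEt (1.1 equiv), CH2Cl2, 0 °C; then 8, −78 → −20 °C; 1 M HCl
Reagents that add atoms: trimethylsilyl triflate, C[Si](C)(C)OS(=O)(=O)C(F)(F)F (silyl group of intermediates 10 and 11 only)
Why: Mukaiyama–Michael addition of the very nucleophilic O-silyl ketene N,O-acetal to the TMSOTf-activated enone should occur at the β-carbon from the convex face (the face of H-3a) of the folded bicycle, which sets the quaternary carbon, and hydrolysis of the silyl enol ether protonates the ring-fusion carbon to the cis-fused ketone, the only low-strain bicyclo[3.3.0] isomer.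

Step 7
Reactants: 12 2-(1,4,4-trimethyl-6-oxooctahydropentalen-1-yl)-N,N-dimethylacetamide
Product: 14 6-[2-(dimethylamino)-2-oxoethyl]-3,3,6-trimethyl-3,3a,4,5,6,6a-hexahydropentalen-1-yl trifluoromethanesulfonate, via potassium enolate 13 (not isolated)
Conditions: KHMDS, THF, −78 °C; then PhNTf2, −78 → 0 °C
Reagents that add atoms: potassium hexamethyldisilazide, C[Si](C)(C)[N-][Si](C)(C)C.[K+] (K of intermediate 13 only); N-phenyl-bis(trifluoromethanesulfonimide), O=S(=O)(N(c1ccccc1)S(=O)(=O)C(F)(F)F)C(F)(F)F
Why: Kinetic deprotonation should take the α-CH2 (the other α-position is a ring-fusion methine flanked by the quaternary carbon, and the amide α-CH2 is far less acidic), and O-triflation fixes the enol regiochemistry.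

Step 8
Reactants: 14 enol triflate
Product: 15 methyl 6-[2-(dimethylamino)-2-oxoethyl]-3,3,6-trimethyl-3,3a,4,5,6,6a-hexahydropentalene-1-carboxylate
Conditions: Pd(OAc)2 (5 mol %), PPh3 (10 mol %), CO (1 atm), MeOH, Et3N, DMF, 50 °C
Reagents that add atoms: carbon monoxide, [C-]#[O+]; methanol, CO
Why: Pd-catalysed methoxycarbonylation of an enol triflate (oxidative addition, CO insertion, methanolysis) is reliable and leaves the ring-fusion centre, which is not vinylogously acidic in the product, unchanged.

Step 9
Reactants: 15 methyl 6-[2-(dimethylamino)-2-oxoethyl]-3,3,6-trimethyl-3,3a,4,5,6,6a-hexahydropentalene-1-carboxylate; 16 ethylene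
Product: 17 methyl 10-[2-(dimethylamino)-2-oxoethyl]-6,6,10-trimethyltricyclo[5.3.0.0^2,5]decane-2-carboxylate
Conditions: hν (300 nm, Pyrex), ethylene (saturated, continuous stream), acetone (solvent and triplet sensitiser), −70 °C
Reagents that add atoms: none
Why: Acetone-sensitised triplet excitation of the cyclopentene-1-carboxylate gives an enoate triplet that cannot relax by twisting in the five-membered ring, adds ethylene stepwise through a 1,4-biradical and closes to the cyclobutane after intersystem crossing; the closest precedents are the sensitised [2+2] photocycloadditions of ethylene to butenolides, cyclopentenones and cycloalkene-1-carboxylates. The four-membered ring is closed as a [2+2] photocycloaddition, which forms both new C–C bonds to the two ethylene carbons in one operation. The two new stereocentres are forced cis on the cyclobutane by the five-membered ring, and their sense relative to the bicycle (convex-face addition expected) is irrelevant because both are destroyed in step 12, so the step is stereoconvergent by design. The selectivity needed is chemoselectivity: cross-addition instead of enoate dimerisation (large excess of ethylene, dilute enoate, low temperature), no photodeconjugation (the β-carbon is flanked by the quaternary CMe2 carbon, so there is no γ-hydrogen), and no reaction elsewhere (the side arm is a saturated tertiary amide without a chromophore above 280 nm). The ester is the helper group: chromophore here, then CH2 radical and finally the exocyclic methylene in steps 10–12.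

Step 10
Reactants: 17 cyclobutane ester
Product: 18 2-[2-(hydroxymethyl)-6,6,10-trimethyltricyclo[5.3.0.0^2,5]decan-10-yl]-N,N-dimethylacetamide
Conditions: LiBH4, MeOH (1 equiv), THF, 0 → 50 °C
Reagents that add atoms: none
Why: Lithium borohydride reduces the methyl ester to the primary alcohol and should leave the tertiary amide untouched.

Step 11
Reactants: 18 primary alcohol
Product: 19 2-[2-(iodomethyl)-6,6,10-trimethyltricyclo[5.3.0.0^2,5]decan-10-yl]-N,N-dimethylacetamide
Conditions: PPh3, I2, imidazole, toluene, 80 °C
Reagents that add atoms: iodine, II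
Why: Garegg–Samuelsson iodination (displacement of the alkoxyphosphonium by iodide) converts the hindered primary alcohol into the radical precursor under non-ionising conditions.

Step 12
Reactants: 19 iodide
Product: 20 2-(1,4,4-trimethyl-8-methylidenedecahydroazulen-1-yl)-N,N-dimethylacetamide (cis-fused; amide arm syn to H-3a and H-8a)
Conditions: Bu3SnH (syringe pump), AIBN (cat.), benzene, 80 °C
Reagents that add atoms: none
Why: Iodine abstraction gives a cyclobutylcarbinyl radical that should open by β-scission of the bond shared by the four- and five-membered rings (strain release, secondary ring radical), so the cyclopentane grows by the two ethylene carbons into the cycloheptane, the radical carbon becomes the exocyclic methylene and the ring radical is reduced by the stannane, as in the radical fragmentation of [2+2] photoadduct-derived iodides; both cyclobutane stereocentres vanish and the ring fusion is untouched.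

Step 13
Reactants: 20 hydroazulene amide
Product: 21 2-(1,4,4-trimethyl-8-methylidenedecahydroazulen-1-yl)acetaldehyde
Conditions: Cp2Zr(H)Cl (1.5 equiv), THF, rt, 20 min; SiO2/H2O work-up
Reagents that add atoms: none
Why: Schwartz reduction of a tertiary amide stops at the zirconated hemiaminal, which collapses to the aldehyde on work-up, and is much faster than hydrozirconation of the 1,1-disubstituted alkene.

Step 14
Reactants: 21 aldehyde; 22 (S)-1-amino-2-(methoxymethyl)pyrrolidine (SAMP)
Product: 23 (E)-SAMP hydrazone of 21
Conditions: CH2Cl2, MgSO4, 0 °C → rt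
Reagents that add atoms: none
Why: Condensation of the aldehyde with the hydrazine gives the E-hydrazone that serves as a chiral azaenolate precursor at the aldehyde oxidation level.

Step 15
Reactants: 23 SAMP hydrazone; 24 furan-2(5H)-one
Product: 27 SAMP hydrazone of 2-(4-hydroxy-5-oxooxolan-3-yl)-2-(1,4,4-trimethyl-8-methylidenedecahydroazulen-1-yl)acetaldehyde (lactone OH trans to the β-substituent), via lithium azaenolate 25 (not isolated), via lithium lactone enolate 26 (not isolated)
Conditions: LDA, THF, 0 °C; then 24, −100 → −78 °C; then 2-(phenylsulfonyl)-3-phenyloxaziridine, −78 °C; aq. NH4Cl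
Reagents that add atoms: lithium diisopropylamide, CC(C)[N-]C(C)C.[Li+] (Li of intermediates 25 and 26 only); 2-(phenylsulfonyl)-3-phenyloxaziridine, O=S(=O)(c1ccccc1)N1OC1c1ccccc1
Why: Enders-type Michael addition of the (E)-azaenolate to the butenolide followed by Davis hydroxylation of the resulting lactone enolate should set the side-chain CH by the (S)-auxiliary (expected to be reinforced by attack anti to the ring-fusion carbon), the lactone β-carbon by a staggered transition state with the two C–H bonds anti and the quaternary carbon turned away from the lactone α-carbon, and the hydroxyl trans to the new β-substituent.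

Step 16
Reactants: 27 hydroxy lactone hydrazone
Product: 28 2-(4-hydroxy-5-oxooxolan-3-yl)-2-(1,4,4-trimethyl-8-methylidenedecahydroazulen-1-yl)acetaldehyde
Conditions: saturated aq. oxalic acid, Et2O, rt
Reagents that add atoms: water, O
Why: Mild biphasic hydrolysis of the hydrazone (auxiliary recoverable) should release the aldehyde without epimerising the hindered α-centre or isomerising the exocyclic alkene.

Step 17
Reactants: 28 hydroxy lactone aldehyde
Product: 29 3-hydroxy-4-[2-hydroxy-1-(1,4,4-trimethyl-8-methylidenedecahydroazulen-1-yl)ethyl]oxolan-2-one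
Conditions: NaBH4 (1 equiv), MeOH, −20 °C
Reagents that add atoms: none
Why: Borohydride reduces the aldehyde far faster than the γ-lactone at low temperature.

Step 18
Reactants: 29 diol
Product: 30 CNP0234964.1
Conditions: Ac2O, pyridine, DMAP (cat.), CH2Cl2, 0 °C → rt
Reagents that add atoms: acetic anhydride, CC(=O)OC(C)=O
Why: Acylation of the primary and the secondary hydroxyl gives the diacetate without touching any stereocentre.

**Compound list**

1 | (R)-(+)-p-menth-1-ene | CC1=CC[C@@H](CC1)C(C)C | starting material
2 | (4R)-1-methyl-4-(propan-2-yl)-7,8,9-trioxabicyclo[4.2.1]nonane (ozonide, one of two bridgehead diastereomers drawn) | C[C@]12CC[C@@H](C(C)C)C[C@H](OO1)O2 | intermediate (not isolated)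
3 | (3R)-6-oxo-3-(propan-2-yl)heptanal | CC(C)[C@@H](CC=O)CCC(C)=O | intermediate
4 | (5S)-2-methyl-5-(propan-2-yl)cyclopent-1-ene-1-carbaldehyde | CC(C)[C@@H]1CCC(C)=C1C=O | intermediate
5 | (5S)-2-methyl-5-(propan-2-yl)cyclopent-1-ene-1-carboxylic acid | CC(C)[C@@H]1CCC(C)=C1C(=O)O | intermediate
6 | (5S)-2-methyl-5-(propan-2-yl)cyclopent-1-ene-1-carbonyl chloride | CC(C)[C@@H]1CCC(C)=C1C(=O)Cl | intermediate (not isolated)
7 | 2-diazo-1-[(5S)-2-methyl-5-(propan-2-yl)cyclopent-1-en-1-yl]ethan-1-one | CC(C)[C@@H]1CCC(C)=C1C(=O)C=[N+]=[N-] | intermediate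
8 | (3aS)-3,3,6-trimethyl-3,3a,4,5-tetrahydropentalen-1(2H)-one | O=C1CC(C)(C)[C@@H]2CCC(C)=C12 | intermediate
9 | N,N-dimethylacetamide | CC(=O)N(C)C | starting material
10 | 1-(dimethylamino)-1-(trimethylsilyloxy)ethene | C=C(O[Si](C)(C)C)N(C)C | intermediate (not isolated)
11 | 2-[1,4,4-trimethyl-6-(trimethylsilyloxy)-1,2,3,3a,4,5-hexahydropentalen-1-yl]-N,N-dimethylacetamide (amide arm syn to H-3a) | C[Si](C)(C)OC1CC(C)(C)[C@@H]2CC[C@@](C)(CC(=O)N(C)C)C=12 | intermediate (not isolated)
12 | 2-(1,4,4-trimethyl-6-oxooctahydropentalen-1-yl)-N,N-dimethylacetamide (cis-fused; amide arm syn to H-3a and H-6a) | O=C1CC(C)(C)[C@@H]2CC[C@@](C)(CC(=O)N(C)C)[C@H]12 | intermediate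
13 | potassium enolate of 12 (enolate towards the ring CH2) | [K+].[O-]C1=CC(C)(C)[C@@H]2CC[C@@](C)(CC(=O)N(C)C)[C@H]12 | intermediate (not isolated)
14 | 6-[2-(dimethylamino)-2-oxoethyl]-3,3,6-trimethyl-3,3a,4,5,6,6a-hexahydropentalen-1-yl trifluoromethanesulfonate (cis-fused) | O=S(=O)(OC1=CC(C)(C)[C@@H]2CC[C@@](C)(CC(=O)N(C)C)[C@H]12)C(F)(F)F | intermediate
15 | methyl 6-[2-(dimethylamino)-2-oxoethyl]-3,3,6-trimethyl-3,3a,4,5,6,6a-hexahydropentalene-1-carboxylate (cis-fused) | COC(=O)C1=CC(C)(C)[C@@H]2CC[C@@](C)(CC(=O)N(C)C)[C@H]12 | intermediate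
16 | ethylene | C=C | starting material
17 | methyl 10-[2-(dimethylamino)-2-oxoethyl]-6,6,10-trimethyltricyclo[5.3.0.0^2,5]decane-2-carboxylate (cyclobutane on the convex face, ester on the concave face) | COC(=O)[C@@]13CC[C@H]3C(C)(C)[C@@H]2CC[C@@](C)(CC(=O)N(C)C)[C@H]12 | intermediate
18 | 2-[2-(hydroxymethyl)-6,6,10-trimethyltricyclo[5.3.0.0^2,5]decan-10-yl]-N,N-dimethylacetamide | OC[C@@]13CC[C@H]3C(C)(C)[C@@H]2CC[C@@](C)(CC(=O)N(C)C)[C@H]12 | intermediate
19 | 2-[2-(iodomethyl)-6,6,10-trimethyltricyclo[5.3.0.0^2,5]decan-10-yl]-N,N-dimethylacetamide | IC[C@@]13CC[C@H]3C(C)(C)[C@@H]2CC[C@@](C)(CC(=O)N(C)C)[C@H]12 | intermediate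
20 | 2-(1,4,4-trimethyl-8-methylidenedecahydroazulen-1-yl)-N,N-dimethylacetamide (cis-fused; arm syn to H-3a and H-8a) | C=C1CCCC(C)(C)[C@@H]2CC[C@@](C)(CC(=O)N(C)C)[C@H]12 | intermediate
21 | 2-(1,4,4-trimethyl-8-methylidenedecahydroazulen-1-yl)acetaldehyde | C=C1CCCC(C)(C)[C@@H]2CC[C@@](C)(CC=O)[C@H]12 | intermediate
22 | (S)-1-amino-2-(methoxymethyl)pyrrolidine (SAMP) | COC[C@@H]1CCCN1N | starting material
23 | (E)-SAMP hydrazone of 21 | C=C1CCCC(C)(C)[C@@H]2CC[C@@](C)(C/C=N/N3CCC[C@H]3COC)[C@H]12 | intermediate
24 | furan-2(5H)-one | O=C1OCC=C1 | starting material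
25 | lithium (E)-azaenolate of 23 | C=C1CCCC(C)(C)[C@@H]2CC[C@@](C)(/C=C/[N-]N3CCC[C@H]3COC)[C@H]12.[Li+] | intermediate (not isolated)
26 | lithium enolate of the lactone Michael adduct | C=C1CCCC(C)(C)[C@@H]2CC[C@@](C)([C@H](/C=N/N4CCC[C@H]4COC)[C@@H]3COC([O-])=C3)[C@H]12.[Li+] | intermediate (not isolated)
27 | SAMP hydrazone of 2-(4-hydroxy-5-oxooxolan-3-yl)-2-(1,4,4-trimethyl-8-methylidenedecahydroazulen-1-yl)acetaldehyde (OH trans to the lactone β-substituent) | C=C1CCCC(C)(C)[C@@H]2CC[C@@](C)([C@H](/C=N/N4CCC[C@H]4COC)[C@@H]3COC(=O)[C@H]3O)[C@H]12 | intermediate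
28 | 2-(4-hydroxy-5-oxooxolan-3-yl)-2-(1,4,4-trimethyl-8-methylidenedecahydroazulen-1-yl)acetaldehyde | C=C1CCCC(C)(C)[C@@H]2CC[C@@](C)([C@H](C=O)[C@@H]3COC(=O)[C@H]3O)[C@H]12 | intermediate
29 | 3-hydroxy-4-[2-hydroxy-1-(1,4,4-trimethyl-8-methylidenedecahydroazulen-1-yl)ethyl]oxolan-2-one | C=C1CCCC(C)(C)[C@@H]2CC[C@@](C)([C@H](CO)[C@@H]3COC(=O)[C@H]3O)[C@H]12 | intermediate
30 | CNP0234964.1, 2-(4-acetoxy-5-oxooxolan-3-yl)-2-(1,4,4-trimethyl-8-methylidenedecahydroazulen-1-yl)ethyl acetate | C=C1CCCC(C)(C)[C@@H]2CC[C@@](C)([C@H](COC(C)=O)[C@@H]3COC(=O)[C@H]3OC(C)=O)[C@H]12 | target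

**Totals and risks**

Total step count: 18. Longest linear sequence: 18 steps (from 1).

Steps most likely to fail, in order of risk: step 15, step 6, step 5.

Step 15. Two things may go wrong: proton transfer from the γ-CH2 of the butenolide to the azaenolate instead of conjugate addition, and poor facial selectivity on the butenolide, which would scramble the lactone β-carbon. The fallback sets out from hydrazone 23 and moves facial control to the acceptor. The same azaenolate (LDA, THF) is added to (5S)-5-[(1S,2R,5S)-menthyloxy]furan-2(5H)-one, O=C1C=C[C@@H](O[C@H]2C[C@@H](C)CC[C@@H]2C(C)C)O1, whose acetal substituent is known to direct nucleophiles to the opposite face. Oxidation of the enolate in the same flask with the oxaziridine should give the menthyloxy lactone hydrazone F1. Aqueous oxalic acid and then aqueous trifluoroacetic acid should cleave the hydrazone and the menthyl acetal to the lactol aldehyde F2 (anomeric mixture). Sodium borohydride reduces both aldehyde functions (the lactol through its open form), and acidification closes the γ-lactone again, which returns to the route at diol 29.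

Step 6. The tetrasubstituted enone may resist conjugate addition (1,2-addition or simple silyl transfer instead), or the nucleophile may enter with poor facial selectivity at the new quaternary carbon. The fallback sets out from enone 8 and replaces the addition by a sigmatropic chirality transfer. Reduction with (R)-Me-CBS and BH3·SMe2 (olefinic side as the large group) should give the allylic alcohol F3 with the hydroxyl on the face of H-3a. Eschenmoser–Claisen rearrangement with N,N-dimethylacetamide dimethyl acetal (xylene, 140 °C) transfers this configuration suprafacially to the quaternary carbon and gives the amide F4 with the alkene moved to the ring fusion. Hydroboration–oxidation (BH3·SMe2, 0 °C; H2O2, NaOH) from the convex face gives the alcohol F5. Dess–Martin oxidation, with equilibration of the ring fusion to cis, returns to the route at keto amide 12.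

Step 5. The unstabilised carbenoid may insert into the allylic methyl C–H (giving an isomeric fused cyclopentenone), dimerise, or the vinyl diazoketone may cyclise to a pyrazole before it reaches the metal. The fallback sets out from acid 5 and uses a stabilised acceptor/acceptor carbenoid, which is more selective for tertiary C–H bonds. Masamune homologation (carbonyldiimidazole, then magnesium methyl malonate) gives the β-keto ester F6. Diazo transfer (p-acetamidobenzenesulfonyl azide, Et3N) gives the diazo keto ester F7. Rh2(OAc)4 should then give the bicyclic β-keto ester F8. Krapcho demethoxycarbonylation (LiCl, wet DMSO, 150 °C) returns to the route at enone 8.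

**Further compounds**

F1 | step 15 | SAMP hydrazone of 2-[4-hydroxy-2-(d-menthyloxy)-5-oxooxolan-3-yl]-2-(1,4,4-trimethyl-8-methylidenedecahydroazulen-1-yl)acetaldehyde (menthyloxy and hydroxyl both trans to the ring substituent between them) | C=C1CCCC(C)(C)[C@@H]2CC[C@@](C)([C@H](/C=N/N4CCC[C@H]4COC)[C@@H]3[C@@H](O[C@H]5C[C@@H](C)CC[C@@H]5C(C)C)OC(=O)[C@H]3O)[C@H]12
F2 | step 15 | 2-(2,4-dihydroxy-5-oxooxolan-3-yl)-2-(1,4,4-trimethyl-8-methylidenedecahydroazulen-1-yl)acetaldehyde (lactol, anomeric mixture) | C=C1CCCC(C)(C)[C@@H]2CC[C@@](C)([C@H](C=O)[C@@H]3C(O)OC(=O)[C@H]3O)[C@H]12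
F3 | step 6 | (1S,3aS)-3,3,6-trimethyl-1,2,3,3a,4,5-hexahydropentalen-1-ol | O[C@H]1CC(C)(C)[C@@H]2CCC(C)=C12
F4 | step 6 | 2-(1,4,4-trimethyl-1,2,3,3a,4,5-hexahydropentalen-1-yl)-N,N-dimethylacetamide (amide arm syn to H-3a) | C1CC(C)(C)[C@@H]2CC[C@@](C)(CC(=O)N(C)C)C=12
F5 | step 6 | 2-(6-hydroxy-1,4,4-trimethyloctahydropentalen-1-yl)-N,N-dimethylacetamide (cis-fused; OH on the convex face) | O[C@H]1CC(C)(C)[C@@H]2CC[C@@](C)(CC(=O)N(C)C)[C@H]12
F6 | step 5 | methyl 3-[(5S)-2-methyl-5-(propan-2-yl)cyclopent-1-en-1-yl]-3-oxopropanoate | CC(C)[C@@H]1CCC(C)=C1C(=O)CC(=O)OC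
F7 | step 5 | methyl 2-diazo-3-[(5S)-2-methyl-5-(propan-2-yl)cyclopent-1-en-1-yl]-3-oxopropanoate | CC(C)[C@@H]1CCC(C)=C1C(=O)C(=[N+]=[N-])C(=O)OC
F8 | step 5 | methyl (3aS)-3,3,6-trimethyl-1-oxo-1,2,3,3a,4,5-hexahydropentalene-2-carboxylate (C-2 epimers, enolisable) | O=C1C(C(=O)OC)C(C)(C)[C@@H]2CCC(C)=C12
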